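## Retrosynthetic overview

1. Disydonol A (9) ⇒ ester 8: the CH2OH of the phenol-donor half is carried as a methyl ester and reduced last.
2. Key disconnection: the ArO–CH2Ar ether C–O bond of 8 ⇒ (S)-sydonol 7 (benzylic alcohol partner) + methyl (S)-sydonate 6 (phenol partner), joined unprotected by a Mitsunobu reaction.
3. 7 ⇐ 6 by ester reduction, so one enantioenriched building block supplies both halves; mismatched pairs become diastereomers in the coupling and can be removed.
4. 6 ⇐ ketoester 1 + the 4-methylpentyl group of bromide 2, by a new phenoxide-anchored catalytic enantioselective ketone alkylation that sets the (S) centre.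
5. No ring is formed; both benzene rings are bought with 1.

Assumption: methyl 4-acetyl-3-hydroxybenzoate (1) and 1-bromo-4-methylpentane (2) are taken as catalogue building blocks.

## Route

Step 1
Reactants: 1 methyl 4-acetyl-3-hydroxybenzoate; 2 1-bromo-4-methylpentane
Product: 6 methyl 3-hydroxy-4-[(2S)-2-hydroxy-6-methylheptan-2-yl]benzoate, via 4-methylpentylmagnesium bromide 3 (not isolated), via bis(4-methylpentyl)zinc 4 (not isolated), via methyl 4-acetyl-3-(triisopropoxytitanyloxy)benzoate 5 (not isolated)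
Conditions: 2, Mg, Et2O; ZnCl2 (0.5 equiv), then 1,4-dioxane, filter, swap to toluene; separately 1, Ti(OiPr)4 (2.2 equiv), toluene, strip iPrOH; chiral bis(sulfonamide)diol ligand L* (trans-cyclohexane-1,2-diamine bis(2-hydroxycamphor-10-sulfonamide), 10 mol%), add 4 (1.8 equiv), 0 °C to rt, 36 h; aqueous Rochelle salt work-up
Reagents that add atoms: none
Why: Proposed new method: chelation-anchored catalytic enantioselective alkylation of an unprotected 2'-hydroxyaryl methyl ketone, in which the phenol is first turned into titanium aryloxide 5, the aryloxide oxygen docks onto the chiral bis(sulfonamide)diolate–titanium catalyst while the ortho C=O stays coordinated and coplanar, the 4-methylpentyl group passes from zinc to titanium and is delivered to the exposed Si face to give the (S)-tertiary alkoxide, and alkylzinc/alkyltitanium species leave the methyl ester alone; the closest known reaction type is the Ti(OiPr)4/chiral bis(sulfonamide)diol-catalysed 1,2-addition of dialkylzincs to simple, non-chelating aryl methyl ketones.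

Step 2
Reactants: 6 methyl 3-hydroxy-4-[(2S)-2-hydroxy-6-methylheptan-2-yl]benzoate (about one quarter of the batch)
Product: 7 (S)-sydonol, 2-[(2S)-2-hydroxy-6-methylheptan-2-yl]-5-(hydroxymethyl)phenol
Conditions: LiAlH4 (3 equiv), THF, 0 °C to rt; Rochelle salt work-up, no acid
Reagents that add atoms: none
Why: LiAlH4 ester reduction gives the benzylic alcohol while the phenoxide and tertiary alkoxide are spectators, so the stereocentre is untouched.

Step 3
Reactants: 7 (S)-sydonol; 6 methyl 3-hydroxy-4-[(2S)-2-hydroxy-6-methylheptan-2-yl]benzoate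
Product: 8 methyl 3-({3-hydroxy-4-[(2S)-2-hydroxy-6-methylheptan-2-yl]phenyl}methoxy)-4-[(2S)-2-hydroxy-6-methylheptan-2-yl]benzoate
Conditions: 6 (3 equiv), PPh3 (1.3 equiv), DIAD (1.3 equiv), THF, 0 °C; 7 added over 2 h, then rt; excess 6 recovered by chromatography
Reagents that add atoms: none
Why: Mitsunobu etherification, in which only the primary benzylic hydroxyl of 7 forms an alkoxyphosphonium ion (tertiary alcohols are inert) and the more acidic, threefold-excess ester phenol 6 displaces Ph3PO by SN2 at CH2, so the joining C–O bond forms without protecting groups and without touching either stereocentre.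

Step 4
Reactants: 8 the coupled methyl ester
Product: 9 disydonol A, 2-[(2S)-2-hydroxy-6-methylheptan-2-yl]-5-({2-[(2S)-2-hydroxy-6-methylheptan-2-yl]-5-(hydroxymethyl)phenoxy}methyl)phenol
Conditions: LiAlH4 (4 equiv), THF, 0 °C to rt; Rochelle salt work-up, no acid
Reagents that add atoms: none
Why: LiAlH4 ester reduction, to which the benzyl aryl ether, the phenol and both tertiary benzylic alcohols are inert at 0 °C to rt, so no stereocentre changes.

## Compound list

1 | methyl 4-acetyl-3-hydroxybenzoate | COC(=O)c1ccc(C(C)=O)c(O)c1 | starting material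
2 | 1-bromo-4-methylpentane | CC(C)CCCBr | starting material
3 | 4-methylpentylmagnesium bromide | CC(C)CCC[Mg]Br | intermediate
4 | bis(4-methylpentyl)zinc | CC(C)CCC[Zn]CCCC(C)C | intermediate
5 | methyl 4-acetyl-3-(triisopropoxytitanyloxy)benzoate | COC(=O)c1ccc(C(C)=O)c(O[Ti](OC(C)C)(OC(C)C)OC(C)C)c1 | intermediate
6 | methyl 3-hydroxy-4-[(2S)-2-hydroxy-6-methylheptan-2-yl]benzoate (methyl (S)-sydonate) | CC(C)CCC[C@](C)(O)c1ccc(C(=O)OC)cc1O | intermediate
7 | (S)-sydonol, 2-[(2S)-2-hydroxy-6-methylheptan-2-yl]-5-(hydroxymethyl)phenol | CC(C)CCC[C@](C)(O)c1ccc(CO)cc1O | intermediate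
8 | methyl 3-({3-hydroxy-4-[(2S)-2-hydroxy-6-methylheptan-2-yl]phenyl}methoxy)-4-[(2S)-2-hydroxy-6-methylheptan-2-yl]benzoate | CC(C)CCC[C@](C)(O)c1ccc(COc2cc(C(=O)OC)ccc2[C@@](C)(O)CCCC(C)C)cc1O | intermediate
9 | disydonol A | CC(C)CCC[C@](C)(O)c1ccc(COc2cc(CO)ccc2[C@@](C)(O)CCCC(C)C)cc1O | target

## Step count and risks

Total step count: 4. Longest linear sequence: 4 (1 → 6 → 7 → 8 → 9).

Steps most likely to fail:

Step 1 (the proposed new step). The titanium aryloxide chelate may be too electron-rich to accept the alkyl group, an uncatalysed path through achiral titanium may lower the ee, and β-hydride transfer may give the secondary alcohol. The facial sense is checked at 7 against natural (S)-sydonol; if it is opposite, the mirror-image ligand is used. The fallback uses known chemistry, sets out from 1 and comes back at 6. O-Benzylation (BnBr, K2CO3, DMF) gives methyl 4-acetyl-3-(benzyloxy)benzoate F1. Catalytic enantioselective allylboration of the ketone (allylB(pin), chiral aminophenol–boron or 3,3'-disubstituted BINOL catalyst, Si-face delivery) gives methyl 3-(benzyloxy)-4-[(2S)-2-hydroxypent-4-en-2-yl]benzoate F2. Cross-metathesis with 3-methylbut-1-ene (Hoveyda–Grubbs II, CH2Cl2, 40 °C, sealed tube) gives methyl 3-(benzyloxy)-4-[(2S,4E)-2-hydroxy-6-methylhept-4-en-2-yl]benzoate F3. Hydrogenation (H2, Pd/C, EtOAc) saturates the alkene and removes the benzyl ether in one operation to give 6.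

Step 3. The phenols of 7 and of product 8 can also be benzylated, giving oligomeric ethers, and the hindered ortho-tert-alkyl phenol may react slowly. The fallback sets out from 7 and comes back at 8, replacing the Mitsunobu reaction by a protected Williamson ether synthesis. Phenol-selective allylation (allyl bromide, K2CO3, acetone) gives {4-[(2S)-2-hydroxy-6-methylheptan-2-yl]-3-(prop-2-en-1-yloxy)phenyl}methanol F4. An Appel reaction (CBr4, PPh3, CH2Cl2, 0 °C) gives (2S)-2-[4-(bromomethyl)-2-(prop-2-en-1-yloxy)phenyl]-6-methylheptan-2-ol F5. Alkylation of 6 (1.1 equiv, K2CO3, DMF, rt) gives methyl 4-[(2S)-2-hydroxy-6-methylheptan-2-yl]-3-({4-[(2S)-2-hydroxy-6-methylheptan-2-yl]-3-(prop-2-en-1-yloxy)phenyl}methoxy)benzoate F6. Deallylation (Pd(PPh3)4 cat., morpholine, THF, rt) gives 8.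

Step 4. Aluminium phenoxide/alkoxide aggregates may stall the reduction, and forcing it risks benzylic C–O hydrogenolysis next to the free phenol. The fallback sets out from 8 and comes back at 9. Saponification (LiOH, THF/H2O, rt; buffer to pH 4–5) gives 3-({3-hydroxy-4-[(2S)-2-hydroxy-6-methylheptan-2-yl]phenyl}methoxy)-4-[(2S)-2-hydroxy-6-methylheptan-2-yl]benzoic acid F7. Borane (BH3·THF, 0 °C to rt) then reduces the acid selectively to 9.

Further compounds
F1 | step 1 | methyl 4-acetyl-3-(benzyloxy)benzoate | COC(=O)c1ccc(C(C)=O)c(OCc2ccccc2)c1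
F2 | step 1 | methyl 3-(benzyloxy)-4-[(2S)-2-hydroxypent-4-en-2-yl]benzoate | C=CC[C@](C)(O)c1ccc(C(=O)OC)cc1OCc1ccccc1
F3 | step 1 | methyl 3-(benzyloxy)-4-[(2S,4E)-2-hydroxy-6-methylhept-4-en-2-yl]benzoate | CC(C)/C=C/C[C@](C)(O)c1ccc(C(=O)OC)cc1OCc1ccccc1
F4 | step 3 | {4-[(2S)-2-hydroxy-6-methylheptan-2-yl]-3-(prop-2-en-1-yloxy)phenyl}methanol | CC(C)CCC[C@](C)(O)c1ccc(CO)cc1OCC=C
F5 | step 3 | (2S)-2-[4-(bromomethyl)-2-(prop-2-en-1-yloxy)phenyl]-6-methylheptan-2-ol | CC(C)CCC[C@](C)(O)c1ccc(CBr)cc1OCC=C
F6 | step 3 | methyl 4-[(2S)-2-hydroxy-6-methylheptan-2-yl]-3-({4-[(2S)-2-hydroxy-6-methylheptan-2-yl]-3-(prop-2-en-1-yloxy)phenyl}methoxy)benzoate | CC(C)CCC[C@](C)(O)c1ccc(COc2cc(C(=O)OC)ccc2[C@@](C)(O)CCCC(C)C)cc1OCC=C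
F7 | step 4 | 3-({3-hydroxy-4-[(2S)-2-hydroxy-6-methylheptan-2-yl]phenyl}methoxy)-4-[(2S)-2-hydroxy-6-methylheptan-2-yl]benzoic acid | CC(C)CCC[C@](C)(O)c1ccc(COc2cc(C(=O)O)ccc2[C@@](C)(O)CCCC(C)C)cc1O
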